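**Retrosynthetic overview**

1. Eudesmane numbering is used: ring A = C1–C5 and C10, ring B = C5–C10, C14 = angular methyl, C15 = oxymethylene carbon, C11–C13 = acrylic acid unit. The last disconnections are the C15–O acyl bond (Mitsunobu with a (Z)-p-coumaric acid fragment from a Still–Gennari olefination) and C11–C12 (carbonylation of the enol triflate of a C7 acetyl group).
2. Ring A is cut at C1–C10 and at C3=C4 in one [3+3] annulation: Giese addition of a C10 radical (hydrogen-atom transfer to a C9=C10 olefin) to a C3 enal (C1–C3), then intramolecular Horner–Wadsworth–Emmons closure from a C4 phosphonoacetate.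
3. Enabling feature: C4 carries C15, which can be held at the ester level, so C3=C4 of ring A is an enoate (olefination retron). C10 is a methyl-bearing quaternary carbon 1,3 to C4 through C5, i.e. the tertiary radical of a 1-methylcyclohexene. The three ring-A carbons between them (C1, C2, C3) are exactly one enal.
4. Ring B with C5 and C7 comes from (S)-carvone: Luche reduction and Johnson–Claisen rearrangement turn the carvone C–O bond into the cis C5–C4 bond and leave the C9=C10 olefin; the isopropenyl group is cut to the C7 acetyl group before the annulation.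
5. Order of ring formation: ring B from the chiral pool, ring A in the key step, then C15 reduction, acrylate carbonylation, esterification and deprotection.

Key step: step 5

Remark: the target is read as the natural trans-fused eudesmane (5α-H, 7β side chain, 10β-methyl; 2R,4aR,8aR), and the 4-methoxybenzyl ether of 4-hydroxybenzaldehyde used in step 9 is taken as a catalogue chemical.

**Route**

Step 1
Reactants: 1 (S)-(+)-carvone
Product: 2 (1S,5S)-2-methyl-5-(prop-1-en-2-yl)cyclohex-2-en-1-ol (cis-carveol, OH cis to isopropenyl)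
Conditions: NaBH4, CeCl3·7H2O, MeOH, 0 °C
Reagents that add atoms: none
Why: Luche 1,2-reduction; axial hydride delivery to the enone carbonyl should give the equatorial alcohol cis to the equatorial isopropenyl group, which fixes the face on which C4 is later delivered.

Step 2
Reactants: 2 (1S,5S)-cis-carveol
Product: 4 ethyl 2-[(1S,5R)-2-methyl-5-(prop-1-en-2-yl)cyclohex-2-en-1-yl]acetate, via mixed ketene acetal 3 (not isolated)
Conditions: MeC(OEt)3 (excess), EtCO2H (cat.), 140–180 °C (sealed tube)
Reagents that add atoms: triethyl orthoacetate CCOC(C)(OCC)OCC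
Why: Johnson–Claisen rearrangement; the suprafacial [3,3] shift of ketene acetal 3 relays the C–O configuration to the new C5–C4 bond on the same face (cis to isopropenyl, the later 5α-H) and moves the olefin to C9=C10.

Step 3
Reactants: 4 ethyl 2-[(1S,5R)-2-methyl-5-(prop-1-en-2-yl)cyclohex-2-en-1-yl]acetate
Product: 7 ethyl 2-(diethoxyphosphoryl)-2-[(1R,5R)-2-methyl-5-(prop-1-en-2-yl)cyclohex-2-en-1-yl]acetate (both epimers at the phosphonate carbon), via lithium ester enolate 5 (not isolated), via diethyl phosphonite ester 6 (not isolated)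
Conditions: LDA, THF, −78 °C; ClP(OEt)2, −78 °C to rt; then 30% H2O2, 0 °C
Reagents that add atoms: diethyl chlorophosphite CCOP(Cl)OCC; hydrogen peroxide OO
Why: C-phosphinylation of an ester enolate with a trivalent phosphorus chloride followed by oxidation to the phosphonate (α-phosphono ester synthesis); the new stereocentre at C4 is inconsequential because C4 becomes sp2 in step 5.

Step 4
Reactants: 7 ethyl 2-(diethoxyphosphoryl)-2-[(1R,5R)-2-methyl-5-(prop-1-en-2-yl)cyclohex-2-en-1-yl]acetate
Product: 9 ethyl 2-[(1R,5R)-5-acetyl-2-methylcyclohex-2-en-1-yl]-2-(diethoxyphosphoryl)acetate, via vicinal diol 8 (not isolated)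
Conditions: K2OsO2(OH)4 (1 mol%), (DHQD)2PHAL (2 mol%), NMO, acetone/H2O, 0 °C; then NaIO4, THF/H2O, rt
Reagents that add atoms: N-methylmorpholine N-oxide C[N+]1([O-])CCOCC1 (oxygen source, relayed to carbon by the osmium catalyst)
Why: catalytic osmium dihydroxylation and periodate glycol cleavage (Lemieux–Johnson-type degradation); the ligand-bound osmium tetroxide should pick the unhindered 1,1-disubstituted isopropenyl olefin over the trisubstituted ring olefin flanked by the branched C5 substituent, leaving the C7 acetyl group as the masked acrylate.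

Step 5
Reactants: 9 ethyl 2-[(1R,5R)-5-acetyl-2-methylcyclohex-2-en-1-yl]-2-(diethoxyphosphoryl)acetate; 10 acrolein
Product: 12 ethyl (4aR,7R,8aR)-7-acetyl-4a-methyl-3,4,4a,5,6,7,8,8a-octahydronaphthalene-1-carboxylate, via Giese aldehyde 11 (not isolated)
Conditions: Fe(acac)3 (30 mol%), PhSiH3, 10 (3 equiv), degassed EtOH/(CH2OH)2, 60 °C; volatiles evaporated; then LiCl, DBU, MeCN, rt
Reagents that add atoms: none
Why: Proposed new method: an iron hydride generated from Fe(acac)3 and PhSiH3 should transfer a hydrogen atom to C9 of the only olefin of 9 (Markovnikov), the tertiary C10 radical adds to the terminal carbon of acrolein 10 (C1–C10 bond) and the α-formyl radical is reduced by divalent iron and protonated by ethanol to aldehyde 11; once excess 10 has been evaporated, LiCl/DBU generates the phosphonate carbanion, which closes ring A by an intramolecular Horner–Wadsworth–Emmons reaction (C3=C4 bond, loss of diethyl phosphate). The closest known reaction types are the iron-catalysed hydrogen-atom-transfer reductive coupling of unactivated olefins with enones and enals (Giese addition of tertiary radicals) and the Michael addition/intramolecular Horner–Wadsworth–Emmons route to cyclohexenecarboxylates; only their merger in one flask as a [3+3] annulation is new. Ring A is closed as a six-membered carbocycle by 6-exo-trig addition of the C4 carbanion to the C3 aldehyde followed by syn-elimination of phosphate, which can only give the endocyclic C3=C4 enoate. The new quaternary stereocentre C10 is set in the radical addition by 1,2-induction from C5: the branched phosphonoacetate substituent shields its own face of the nearly planar radical, so acrolein should add anti to it, placing C1 trans to C4 and the methyl group cis to the C7 acetyl group, which is the trans-decalin after ring closure. The step needs chemoselective radical generation and capture, secured by 9 carrying a single electron-rich olefin (the isopropenyl group was cut in step 4) and by 10 being the only radical acceptor, and it needs the base to be withheld until 10 is removed so that the phosphonate anion cannot add to it.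

Step 6
Reactants: 12 ethyl (4aR,7R,8aR)-7-acetyl-4a-methyl-3,4,4a,5,6,7,8,8a-octahydronaphthalene-1-carboxylate
Product: 14 ethyl (4aR,7R,8aR)-4a-methyl-7-{1-[(trifluoromethanesulfonyl)oxy]ethenyl}-3,4,4a,5,6,7,8,8a-octahydronaphthalene-1-carboxylate, via potassium enolate 13 (not isolated)
Conditions: KHMDS, THF, −78 °C; PhNTf2, −78 to 0 °C
Reagents that add atoms: N-phenylbis(trifluoromethanesulfonimide) O=S(=O)(N(c1ccccc1)S(=O)(=O)C(F)(F)F)C(F)(F)F
Why: kinetic deprotonation of the methyl ketone at CH3 and O-sulfonylation of the enolate (enol triflate synthesis); at −78 °C the ketone should be deprotonated far faster than the enoate, and the equatorial C7 configuration, α to the ketone since step 4 and thermodynamically preferred, is fixed for good once the triflate is formed.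

Step 7
Reactants: 14 enol triflate ethyl ester
Product: 15 1-[(2R,4aR,8aR)-8-(hydroxymethyl)-4a-methyl-1,2,3,4,4a,5,6,8a-octahydronaphthalen-2-yl]ethenyl trifluoromethanesulfonate
Conditions: i-Bu2AlH (2.5 equiv), CH2Cl2, −78 °C; Rochelle salt work-up
Reagents that add atoms: none
Why: 1,2-reduction of the α,β-unsaturated ester to the allylic alcohol with i-Bu2AlH; enol triflates are inert to the hydride at −78 °C.

Step 8
Reactants: 15 enol triflate allylic alcohol
Product: 16 4-methoxybenzyl 2-[(2R,4aR,8aR)-8-(hydroxymethyl)-4a-methyl-1,2,3,4,4a,5,6,8a-octahydronaphthalen-2-yl]prop-2-enoate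
Conditions: Pd(OAc)2 (5 mol%), dppp, CO (1 atm), 4-methoxybenzyl alcohol (10 equiv), Et3N, DMF, 60 °C
Reagents that add atoms: carbon monoxide [C-]#[O+]; 4-methoxybenzyl alcohol COc1ccc(CO)cc1
Why: palladium-catalysed alkoxycarbonylation of an enol triflate (oxidative addition to zerovalent palladium, CO insertion, alcoholysis of the acyl complex); the external alcohol is in large excess over the substrate's own allylic hydroxyl, which palladium does not ionise.

Step 9
Reactants: 17 4-[(4-methoxybenzyl)oxy]benzaldehyde; 18 methyl 2-[bis(2,2,2-trifluoroethoxy)phosphoryl]acetate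
Product: 20 methyl (2Z)-3-{4-[(4-methoxybenzyl)oxy]phenyl}prop-2-enoate, via potassium phosphonate carbanion 19 (not isolated)
Conditions: 18, KHMDS, 18-crown-6, THF, −78 °C; then 17, −78 °C
Reagents that add atoms: none
Why: Still–Gennari olefination; the electron-poor bis(trifluoroethyl) phosphonate under dissociating conditions eliminates irreversibly from the kinetic adduct and should give the Z cinnamate.

Step 10
Reactants: 20 methyl (2Z)-3-{4-[(4-methoxybenzyl)oxy]phenyl}prop-2-enoate
Product: 21 (2Z)-3-{4-[(4-methoxybenzyl)oxy]phenyl}prop-2-enoic acid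
Conditions: LiOH, THF/MeOH/H2O, rt, dark; then 1 M HCl to pH 3
Reagents that add atoms: lithium hydroxide [Li+].[OH-]
Why: ester saponification; the 4-methoxybenzyl aryl ether and the Z olefin are stable to cold aqueous base in the dark.

Step 11
Reactants: 16 4-methoxybenzyl acrylate allylic alcohol; 21 (Z)-acid
Product: 22 4-methoxybenzyl 2-[(2R,4aR,8aR)-8-({[(2Z)-3-{4-[(4-methoxybenzyl)oxy]phenyl}prop-2-enoyl]oxy}methyl)-4a-methyl-1,2,3,4,4a,5,6,8a-octahydronaphthalen-2-yl]prop-2-enoate
Conditions: PPh3, DIAD, THF, 0 °C, dark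
Reagents that add atoms: none
Why: Mitsunobu esterification; the carboxylate of 21 displaces the phosphonium-activated primary allylic oxygen of 16 by SN2, so the acid is never activated at the acyl carbon and the Z geometry should be kept.

Step 12
Reactants: 22 bis(4-methoxybenzyl)-protected target
Product: 23 2-[(2R,4aR,8aR)-8-({[(2Z)-3-(4-hydroxyphenyl)prop-2-enoyl]oxy}methyl)-4a-methyl-1,2,3,4,4a,5,6,8a-octahydronaphthalen-2-yl]prop-2-enoic acid (CNP0183482.1)
Conditions: TFA (10% v/v), pentamethylbenzene (5 equiv), CH2Cl2, 0 °C, dark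
Reagents that add atoms: none
Why: acidolysis of the 4-methoxybenzyl ester and aryl ether with pentamethylbenzene as a non-reducing cation trap; the allylic ester, both olefins and the Z cinnamate should be stable to dilute TFA at 0 °C.

**Compound list**

1 | (S)-(+)-carvone, (5S)-2-methyl-5-(prop-1-en-2-yl)cyclohex-2-en-1-one | CC(=C)[C@@H]1CC(=O)C(C)=CC1 | starting material
2 | (1S,5S)-2-methyl-5-(prop-1-en-2-yl)cyclohex-2-en-1-ol (cis-carveol) | CC(=C)[C@@H]1C[C@H](O)C(C)=CC1 | intermediate
3 | 1-ethoxyvinyl ether of 2 (mixed ketene acetal, not isolated) | CC(=C)[C@@H]1C[C@H](OC(=C)OCC)C(C)=CC1 | intermediate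
4 | ethyl 2-[(1S,5R)-2-methyl-5-(prop-1-en-2-yl)cyclohex-2-en-1-yl]acetate | CC(=C)[C@@H]1CC=C(C)[C@H](CC(=O)OCC)C1 | intermediate
5 | lithium enolate of 4 (not isolated) | CC(=C)[C@@H]1CC=C(C)[C@H](C=C([O-])OCC)C1.[Li+] | intermediate
6 | ethyl 2-(diethoxyphosphanyl)-2-[(1R,5R)-2-methyl-5-(prop-1-en-2-yl)cyclohex-2-en-1-yl]acetate (not isolated) | CC(=C)[C@@H]1CC=C(C)[C@H](C(C(=O)OCC)P(OCC)OCC)C1 | intermediate
7 | ethyl 2-(diethoxyphosphoryl)-2-[(1R,5R)-2-methyl-5-(prop-1-en-2-yl)cyclohex-2-en-1-yl]acetate | CC(=C)[C@@H]1CC=C(C)[C@H](C(C(=O)OCC)P(=O)(OCC)OCC)C1 | intermediate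
8 | ethyl 2-(diethoxyphosphoryl)-2-[(1R,5R)-5-(1,2-dihydroxypropan-2-yl)-2-methylcyclohex-2-en-1-yl]acetate (not isolated) | CC(O)(CO)[C@@H]1CC=C(C)[C@H](C(C(=O)OCC)P(=O)(OCC)OCC)C1 | intermediate
9 | ethyl 2-[(1R,5R)-5-acetyl-2-methylcyclohex-2-en-1-yl]-2-(diethoxyphosphoryl)acetate | CC(=O)[C@@H]1CC=C(C)[C@H](C(C(=O)OCC)P(=O)(OCC)OCC)C1 | intermediate
10 | acrolein (prop-2-enal) | C=CC=O | starting material
11 | ethyl 2-[(1R,2S,5R)-5-acetyl-2-methyl-2-(3-oxopropyl)cyclohexyl]-2-(diethoxyphosphoryl)acetate (not isolated) | CC(=O)[C@@H]1CC[C@@](C)(CCC=O)[C@H](C(C(=O)OCC)P(=O)(OCC)OCC)C1 | intermediate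
12 | ethyl (4aR,7R,8aR)-7-acetyl-4a-methyl-3,4,4a,5,6,7,8,8a-octahydronaphthalene-1-carboxylate | CC(=O)[C@@H]1CC[C@@]2(C)CCC=C(C(=O)OCC)[C@@H]2C1 | intermediate
13 | potassium enolate of 12 at the methyl group (not isolated) | C=C([O-])[C@@H]1CC[C@@]2(C)CCC=C(C(=O)OCC)[C@@H]2C1.[K+] | intermediate
14 | ethyl (4aR,7R,8aR)-4a-methyl-7-{1-[(trifluoromethanesulfonyl)oxy]ethenyl}-3,4,4a,5,6,7,8,8a-octahydronaphthalene-1-carboxylate | C=C(OS(=O)(=O)C(F)(F)F)[C@@H]1CC[C@@]2(C)CCC=C(C(=O)OCC)[C@@H]2C1 | intermediate
15 | 1-[(2R,4aR,8aR)-8-(hydroxymethyl)-4a-methyl-1,2,3,4,4a,5,6,8a-octahydronaphthalen-2-yl]ethenyl trifluoromethanesulfonate | C=C(OS(=O)(=O)C(F)(F)F)[C@@H]1CC[C@@]2(C)CCC=C(CO)[C@@H]2C1 | intermediate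
16 | 4-methoxybenzyl 2-[(2R,4aR,8aR)-8-(hydroxymethyl)-4a-methyl-1,2,3,4,4a,5,6,8a-octahydronaphthalen-2-yl]prop-2-enoate | C=C(C(=O)OCc1ccc(OC)cc1)[C@@H]1CC[C@@]2(C)CCC=C(CO)[C@@H]2C1 | intermediate
17 | 4-[(4-methoxybenzyl)oxy]benzaldehyde | COc1ccc(COc2ccc(C=O)cc2)cc1 | starting material
18 | methyl 2-[bis(2,2,2-trifluoroethoxy)phosphoryl]acetate | COC(=O)CP(=O)(OCC(F)(F)F)OCC(F)(F)F | starting material
19 | potassium carbanion of 18 (not isolated) | COC(=O)[CH-]P(=O)(OCC(F)(F)F)OCC(F)(F)F.[K+] | intermediate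
20 | methyl (2Z)-3-{4-[(4-methoxybenzyl)oxy]phenyl}prop-2-enoate | COC(=O)/C=C\c1ccc(OCc2ccc(OC)cc2)cc1 | intermediate
21 | (2Z)-3-{4-[(4-methoxybenzyl)oxy]phenyl}prop-2-enoic acid | OC(=O)/C=C\c1ccc(OCc2ccc(OC)cc2)cc1 | intermediate
22 | 4-methoxybenzyl 2-[(2R,4aR,8aR)-8-({[(2Z)-3-{4-[(4-methoxybenzyl)oxy]phenyl}prop-2-enoyl]oxy}methyl)-4a-methyl-1,2,3,4,4a,5,6,8a-octahydronaphthalen-2-yl]prop-2-enoate | C=C(C(=O)OCc1ccc(OC)cc1)[C@@H]1CC[C@@]2(C)CCC=C(COC(=O)/C=C\c3ccc(OCc4ccc(OC)cc4)cc3)[C@@H]2C1 | intermediate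
23 | 2-[(2R,4aR,8aR)-8-({[(2Z)-3-(4-hydroxyphenyl)prop-2-enoyl]oxy}methyl)-4a-methyl-1,2,3,4,4a,5,6,8a-octahydronaphthalen-2-yl]prop-2-enoic acid | C=C(C(=O)O)[C@@H]1CC[C@@]2(C)CCC=C(COC(=O)/C=C\c3ccc(O)cc3)[C@@H]2C1 | target

**Step count and risks**

Total step count: 12 (steps 1–8, 11 and 12 on the main line; steps 9 and 10 for the acid fragment).
Longest linear sequence: 10 steps (1–8, 11, 12).

Steps most likely to fail:

1. Step 5 (proposed new method). What may go wrong: poor facial selectivity of the radical addition at C10, reduction of the newly formed aldehyde by silane residues once base is added, or addition of the phosphonate anion to acrolein that was not fully removed. Fallback in known chemistry, with the two bond formations separated: from 9, the hydrogen-atom-transfer Giese coupling with acrolein is run alone, aldehyde 11 is isolated by aqueous work-up and chromatography (removing silane residues, acrolein oligomers and any C10 epimer), and the ring is then closed in a separate Masamune–Roush olefination (LiCl, DBU, MeCN), which comes back to the route at 12. This fallback makes no compound outside the list (F0).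

2. Step 4. What may go wrong: loss of chemoselectivity between the two olefins, with competing osmylation of the ring olefin that the key step needs. Fallback: the isopropenyl group is cut while the ring olefin is still a deactivated enone. From 1, ozonolysis (O3, CH2Cl2/MeOH, −78 °C; Me2S) gives (S)-5-acetyl-2-methylcyclohex-2-en-1-one F1. Selective ketalisation of the saturated ketone (ethylene glycol, PPTS, benzene, water removal) gives (S)-2-methyl-5-(2-methyl-1,3-dioxolan-2-yl)cyclohex-2-en-1-one F2. Luche reduction gives (1S,5S)-2-methyl-5-(2-methyl-1,3-dioxolan-2-yl)cyclohex-2-en-1-ol F3. Johnson–Claisen rearrangement through its 1-ethoxyvinyl ether F4 gives ethyl 2-[(1S,5R)-2-methyl-5-(2-methyl-1,3-dioxolan-2-yl)cyclohex-2-en-1-yl]acetate F5. Phosphorylation as in step 3, through the lithium enolate of F5 F6 and ethyl 2-(diethoxyphosphanyl)-2-[(1R,5R)-2-methyl-5-(2-methyl-1,3-dioxolan-2-yl)cyclohex-2-en-1-yl]acetate F7, gives ethyl 2-(diethoxyphosphoryl)-2-[(1R,5R)-2-methyl-5-(2-methyl-1,3-dioxolan-2-yl)cyclohex-2-en-1-yl]acetate F8. Mild aqueous acid (PPTS, acetone/H2O) then removes the dioxolane and comes back to the route at 9.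

3. Step 8. What may go wrong: acylation of the substrate's own allylic hydroxyl by the acyl-palladium intermediate (oligoester formation) or palladium-hydride isomerisation of the allylic alcohol. Fallback with temporary protection: from 15, silylation (TBSCl, imidazole, DMF) gives 1-[(2R,4aR,8aR)-8-({[tert-butyl(dimethyl)silyl]oxy}methyl)-4a-methyl-1,2,3,4,4a,5,6,8a-octahydronaphthalen-2-yl]ethenyl trifluoromethanesulfonate F9. Alkoxycarbonylation under the step 8 conditions gives 4-methoxybenzyl 2-[(2R,4aR,8aR)-8-({[tert-butyl(dimethyl)silyl]oxy}methyl)-4a-methyl-1,2,3,4,4a,5,6,8a-octahydronaphthalen-2-yl]prop-2-enoate F10. HF·pyridine in THF/pyridine removes the silyl ether and comes back to the route at 16.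

**Further compounds**

F0 | step 5 | none | none
F1 | step 4 | (S)-5-acetyl-2-methylcyclohex-2-en-1-one | CC(=O)[C@@H]1CC(=O)C(C)=CC1
F2 | step 4 | (S)-2-methyl-5-(2-methyl-1,3-dioxolan-2-yl)cyclohex-2-en-1-one | CC2(OCCO2)[C@@H]1CC(=O)C(C)=CC1
F3 | step 4 | (1S,5S)-2-methyl-5-(2-methyl-1,3-dioxolan-2-yl)cyclohex-2-en-1-ol | CC2(OCCO2)[C@@H]1C[C@H](O)C(C)=CC1
F4 | step 4 | 1-ethoxyvinyl ether of F3 (ketene acetal, not isolated) | CC2(OCCO2)[C@@H]1C[C@H](OC(=C)OCC)C(C)=CC1
F5 | step 4 | ethyl 2-[(1S,5R)-2-methyl-5-(2-methyl-1,3-dioxolan-2-yl)cyclohex-2-en-1-yl]acetate | CC2(OCCO2)[C@@H]1CC=C(C)[C@H](CC(=O)OCC)C1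
F6 | step 4 | lithium enolate of F5 (not isolated) | CC2(OCCO2)[C@@H]1CC=C(C)[C@H](C=C([O-])OCC)C1.[Li+]
F7 | step 4 | ethyl 2-(diethoxyphosphanyl)-2-[(1R,5R)-2-methyl-5-(2-methyl-1,3-dioxolan-2-yl)cyclohex-2-en-1-yl]acetate (not isolated) | CC2(OCCO2)[C@@H]1CC=C(C)[C@H](C(C(=O)OCC)P(OCC)OCC)C1
F8 | step 4 | ethyl 2-(diethoxyphosphoryl)-2-[(1R,5R)-2-methyl-5-(2-methyl-1,3-dioxolan-2-yl)cyclohex-2-en-1-yl]acetate | CC2(OCCO2)[C@@H]1CC=C(C)[C@H](C(C(=O)OCC)P(=O)(OCC)OCC)C1
F9 | step 8 | 1-[(2R,4aR,8aR)-8-({[tert-butyl(dimethyl)silyl]oxy}methyl)-4a-methyl-1,2,3,4,4a,5,6,8a-octahydronaphthalen-2-yl]ethenyl trifluoromethanesulfonate | C=C(OS(=O)(=O)C(F)(F)F)[C@@H]1CC[C@@]2(C)CCC=C(CO[Si](C)(C)C(C)(C)C)[C@@H]2C1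
F10 | step 8 | 4-methoxybenzyl 2-[(2R,4aR,8aR)-8-({[tert-butyl(dimethyl)silyl]oxy}methyl)-4a-methyl-1,2,3,4,4a,5,6,8a-octahydronaphthalen-2-yl]prop-2-enoate | C=C(C(=O)OCc1ccc(OC)cc1)[C@@H]1CC[C@@]2(C)CCC=C(CO[Si](C)(C)C(C)(C)C)[C@@H]2C1
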